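**Retrosynthetic overview**
1. The (2S)-flavanone C ring is the last ring formed, by catalytic enantioselective intramolecular oxa-Michael closure of a 2'-hydroxychalcone that carries the 5-O-MOM group (the only new stereocentre).
2. The chalcone comes from a late Claisen–Schmidt coupling of two similar-sized fragments: ketone **11** (A ring, prenylated, 2'-OH free) and aldehyde **20** (B ring, prenylated).
3. **11** comes from resorcinol. Ir-catalysed meta C–H borylation/oxidation gives the phloroglucinol oxidation pattern, then two directed ortho-lithiations install the prenyl and acetyl groups.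
4. **20** comes from 4-bromophenol by allyl ether formation, Claisen rearrangement, MOM protection, cross-metathesis to the prenyl group, and Li–Br exchange/formylation.

Assumptions: MOM = CH2OCH3, prenyl = 3-methylbut-2-enyl, and the SMILES given corresponds to (2S), as for natural material. Numbers go to substrates, building blocks, intermediates and the target. Catalysts, bases and solvents are named only in the conditions.

---

**A-ring fragment**

**Step 1**
Reactants: **1** resorcinol; **2** chloromethyl methyl ether (MOMCl)
Product: **3** 1,3-bis(methoxymethoxy)benzene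
Conditions: NaH, THF/DMF, 0 °C → rt
Reagents that add atoms: MOMCl (**2**), COCCl
Why: Williamson-type O-alkylation protects both phenols as base-stable acetals that later act as directing groups.

**Step 2**
Reactants: **3**
Product: **4** 3,5-bis(methoxymethoxy)phenol
Conditions: (i) B2pin2, [Ir(OMe)(cod)]2 (cat.), dtbpy (cat.), THF, 80 °C; (ii) same pot, H2O2 (aq.), NaOH, THF, 0 °C → rt
Reagents that add atoms: hydrogen peroxide, OO (supplies the phenolic O)
Why: Ir-catalysed C–H borylation is sterically controlled and occurs only at C5, meta to both OMOM groups. Basic peroxide oxidation converts the C–B bond to C–OH, which leaves the acid-labile MOM groups intact.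

**Step 3**
Reactants: **4**; **2** MOMCl
Product: **5** 1,3,5-tris(methoxymethoxy)benzene
Conditions: NaH, THF, 0 °C → rt
Reagents that add atoms: MOMCl (**2**), COCCl
Why: O-alkylation gives the symmetric tri-protected phloroglucinol needed for directed ortho-metalation.

**Step 4**
Reactants: **5**; **6** prenyl bromide
Product: **7** 2-(3-methylbut-2-enyl)-1,3,5-tris(methoxymethoxy)benzene
Conditions: n-BuLi, THF, 0 °C, 1 h; then CuI (10 mol%), prenyl bromide, –78 °C → rt
Reagents that add atoms: prenyl bromide (**6**), CC(C)=CCBr
Why: The position flanked by two OMOM groups is lithiated (directed ortho-metalation). Cu(I)-catalysed SN2 alkylation of the aryl-copper species then attaches the prenyl group. All ring CH positions are equivalent, so there is no regiochemical issue.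

**Step 5**
Reactants: **7**; **8** N-methoxy-N-methylacetamide
Product: **9** 1-[3-(3-methylbut-2-enyl)-2,4,6-tris(methoxymethoxy)phenyl]ethan-1-one
Conditions: n-BuLi, THF, 0 °C, 1 h; then **8**, –78 °C → rt
Reagents that add atoms: N-methoxy-N-methylacetamide (**8**), CC(=O)N(C)OC
Why: A second directed ortho-lithiation occurs at the remaining doubly OMOM-flanked CH, meta to the prenyl group. Addition to the Weinreb amide stops at the ketone.

**Step 6**
Reactants: **9**
Product: **10** 1-[2,4,6-trihydroxy-3-(3-methylbut-2-enyl)phenyl]ethan-1-one
Conditions: 3 M HCl, MeOH, 40 °C, 3 h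
Reagents that add atoms: none
Why: Acid-catalysed acetal hydrolysis removes all three MOM groups. The prenyl group and ketone are untouched under these mild conditions.

**Step 7**
Reactants: **10**; **2** MOMCl
Product: **11** 1-[2-hydroxy-3-(3-methylbut-2-enyl)-4,6-bis(methoxymethoxy)phenyl]ethan-1-one
Conditions: MOMCl (2.1 equiv), i-Pr2NEt, CH2Cl2, 0 °C
Reagents that add atoms: MOMCl (**2**), COCCl
Why: Selective O-alkylation. The acidic, unhindered 4'-OH reacts first, then the 6'-OH. The 2'-OH, which is flanked by the prenyl group and chelated to C=O, stays free. This identifies it as the future ring oxygen (O1), so the prenyl ends up at C8.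

---

**B-ring fragment**

**Step 8**
Reactants: **12** 4-bromophenol; **13** allyl bromide
Product: **14** 1-(allyloxy)-4-bromobenzene
Conditions: K2CO3, acetone, reflux
Reagents that add atoms: allyl bromide (**13**), C=CCBr
Why: Williamson ether synthesis.

**Step 9**
Reactants: **14**
Product: **15** 2-allyl-4-bromophenol
Conditions: neat (or PhNEt2), 200 °C, 3 h
Reagents that add atoms: none
Why: Aromatic Claisen [3,3] rearrangement. The para position is blocked by Br, so the allyl group goes only to the ortho position.

**Step 10**
Reactants: **15**; **2** MOMCl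
Product: **16** 2-allyl-4-bromo-1-(methoxymethoxy)benzene
Conditions: i-Pr2NEt, CH2Cl2, 0 °C → rt
Reagents that add atoms: MOMCl (**2**), COCCl
Why: Protects the phenol as an acetal so it survives the organolithium step later.

**Step 11**
Reactants: **16**; **17** 2-methyl-2-butene
Product: **18** 4-bromo-2-(3-methylbut-2-enyl)-1-(methoxymethoxy)benzene
Conditions: Grubbs II (5 mol%), 1,4-benzoquinone (10 mol%), CH2Cl2, 40 °C, 16 h
Reagents that add atoms: 2-methyl-2-butene (**17**), CC=C(C)C
Why: Olefin cross-metathesis converts the terminal allyl CH=CH2 into the trisubstituted prenyl alkene, releasing propene. Benzoquinone suppresses Ru–H-mediated alkene isomerisation.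

**Step 12**
Reactants: **18**; **19** N,N-dimethylformamide
Product: **20** 3-(3-methylbut-2-enyl)-4-(methoxymethoxy)benzaldehyde
Conditions: n-BuLi, THF, –78 °C, 30 min; then DMF, –78 → 0 °C; aq. NH4Cl
Reagents that add atoms: DMF (**19**), CN(C)C=O
Why: Fast Br–Li exchange gives the aryllithium, and formylation with DMF gives the aldehyde. The prenyl alkene and the MOM group are unaffected at –78 °C.

---

**Coupling and endgame**

**Step 13**
Reactants: **11** ketone; **20** aldehyde
Product: **21** (E)-chalcone
Conditions: KOH (5 equiv), EtOH/H2O, 0 °C → rt, 48 h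
Reagents that add atoms: none
Why: Claisen–Schmidt aldol condensation joins the two fragments. E1cB dehydration gives the E-enone, and the MOM acetals are base-stable.

**Step 14**
Reactants: **21**
Product: **22** (2S)-5,7,4'-tris(methoxymethoxy)-8,3'-bis(3-methylbut-2-enyl)flavanone
Conditions: quinine- or quinidine-derived bifunctional thiourea (10–20 mol%; pseudoenantiomer chosen for the (2S) product), toluene, 0 °C → rt, 3–5 d
Reagents that add atoms: none
Why: Catalytic enantioselective intramolecular oxa-Michael addition of the only free phenol (2'-OH). The thiourea activates the enone and the tertiary amine delivers the phenoxide to one enone face, setting C2 as (S). The catalyst that gives this enantiomer is identified in a first screen. Regiochemistry is fixed because the 6'-OH is protected.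

**Step 15**
Reactants: **22**
Product: **23** euchrestaflavanone A, (2S)-5,7,4'-trihydroxy-8,3'-bis(3-methylbut-2-enyl)flavanone
Conditions: 2 M HCl, MeOH/THF (1:1), 35 °C, 12–24 h
Reagents that add atoms: none
Why: Acid hydrolysis of the three aryl MOM acetals. C2 is not epimerised because no base is used, and the 5-OH/C4=O chelate stabilises the product.

---

**Compound list**

| No. | Name | SMILES | Role |
|---|---|---|---|
| 1 | resorcinol | Oc1cccc(O)c1 | starting material |
| 2 | chloromethyl methyl ether | ClCOC | starting material (reagent) |
| 3 | 1,3-bis(methoxymethoxy)benzene | COCOc1cccc(OCOC)c1 | intermediate |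
| 4 | 3,5-bis(methoxymethoxy)phenol | COCOc1cc(O)cc(OCOC)c1 | intermediate |
| 5 | 1,3,5-tris(methoxymethoxy)benzene | COCOc1cc(OCOC)cc(OCOC)c1 | intermediate |
| 6 | prenyl bromide | CC(C)=CCBr | starting material |
| 7 | 2-prenyl-1,3,5-tris(methoxymethoxy)benzene | CC(C)=CCc1c(OCOC)cc(OCOC)cc1OCOC | intermediate |
| 8 | N-methoxy-N-methylacetamide | CC(=O)N(C)OC | starting material |
| 9 | 1-[3-prenyl-2,4,6-tris(MOMO)phenyl]ethanone | CC(=O)c1c(OCOC)cc(OCOC)c(CC=C(C)C)c1OCOC | intermediate |
| 10 | 2',4',6'-trihydroxy-3'-prenylacetophenone | CC(=O)c1c(O)cc(O)c(CC=C(C)C)c1O | intermediate |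
| 11 | 2'-hydroxy-4',6'-bis(MOMO)-3'-prenylacetophenone | CC(=O)c1c(O)c(CC=C(C)C)c(OCOC)cc1OCOC | intermediate (A fragment) |
| 12 | 4-bromophenol | Oc1ccc(Br)cc1 | starting material |
| 13 | allyl bromide | C=CCBr | starting material |
| 14 | 1-(allyloxy)-4-bromobenzene | C=CCOc1ccc(Br)cc1 | intermediate |
| 15 | 2-allyl-4-bromophenol | C=CCc1cc(Br)ccc1O | intermediate |
| 16 | 2-allyl-4-bromo-1-(MOMO)benzene | C=CCc1cc(Br)ccc1OCOC | intermediate |
| 17 | 2-methyl-2-butene | CC=C(C)C | starting material |
| 18 | 4-bromo-2-prenyl-1-(MOMO)benzene | CC(C)=CCc1cc(Br)ccc1OCOC | intermediate |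
| 19 | N,N-dimethylformamide | CN(C)C=O | starting material (reagent) |
| 20 | 3-prenyl-4-(MOMO)benzaldehyde | CC(C)=CCc1cc(C=O)ccc1OCOC | intermediate (B fragment) |
| 21 | (E)-chalcone | CC(C)=CCc1cc(/C=C/C(=O)c2c(O)c(CC=C(C)C)c(OCOC)cc2OCOC)ccc1OCOC | intermediate |
| 22 | (2S)-tris-MOM flavanone | CC(C)=CCc1cc([C@@H]2CC(=O)c3c(OCOC)cc(OCOC)c(CC=C(C)C)c3O2)ccc1OCOC | intermediate |
| 23 | euchrestaflavanone A | CC(C)=CCc1cc([C@@H]2CC(=O)c3c(O)cc(O)c(CC=C(C)C)c3O2)ccc1O | target |

---

**Step count:** 15 steps in total.

**Longest linear sequence:** 10 steps (Steps 1–7, then 13–15), which is exactly two thirds of the total.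

**Three steps most likely to fail**
1. **Step 14 (enantioselective oxa-Michael).** Ring closure is reversible and ee may be only moderate. Fallback: cyclise the chalcone racemically (NaOAc, EtOH, reflux), then resolve the flavanone by preparative chiral SFC/HPLC. The resolution must be run on the MOM-protected flavanone, before Step 15.
2. **Step 4 (direct prenylation of the aryllithium).** Allylic coupling could give SN2′ (reverse-prenyl) product. Fallback: alkylate with allyl bromide instead, carry the allyl group through Steps 5–7, and convert it to prenyl by cross-metathesis with 2-methyl-2-butene on ketone **11**, as in Step 11.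
3. **Step 7 (selective bis-MOM protection).** The 2'-OH may not be left free selectively. Fallback: avoid prenylation at this stage. Make the unprenylated symmetric tris-MOM acetophenone, mono-deprotect it (no regiochemical issue by symmetry), then O-allylate, Claisen-rearrange and cross-metathesise. That puts the prenyl group regiospecifically next to the free oxygen.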